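## Retrosynthetic overview

1. Target 26 ⇐ C8 alcohol 25 ⇐ silyl ether 24 ⇐ butenolide 23: the methacrylate goes on last, and syn-hydrogenation of the 7(11)-ene from the H-6 face sets C7 and C11.
2. 23 ⇐ acyclic epoxy aldehyde / alkenyl iodide 21: the C6–C7 bond (the bond made when a farnesyl chain closes to the germacrane ring) is formed by NiCl2/CrCl2 alkenylation, and the C6 alkoxide then lactonises onto C12, as in germacranolide biogenesis.
3. 21 ⇐ ynoate 16 (iodide/formaldehyde halo-aldol brings C13; Sharpless epoxidation of the neryl (Z)-allylic alcohol makes the oxirane) ⇐ aldehyde 12 + methyl propiolate (sets C8).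
4. 12 ⇐ diketone 8 + thioester silyl ketene acetal 10 (copper–bisoxazoline aldol sets C10) ⇐ nerol (C1–C6 and C15).
5. Ring order: oxirane on the open chain, then the ten-membered carbocycle, then the γ-lactone in the same operation.

Assumption: the SMILES is taken literally (cis-4,5-epoxide, cis-fused lactone with H-6, H-7, H-11 cis; 4R,5S,6S,7S,8S,10R,11R), and the ligand enantiomers in steps 6 and 8 are chosen by analogy with pyruvate esters and simple aldehydes; if either sense is opposite, the antipodal ligand is used.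

Abbreviations: PMB = 4-methoxybenzyl, TMS = trimethylsilyl, TBS = tert-butyldimethylsilyl. C-locants in the text and in the names of ring compounds are germacrane locants (C12 = lactone carbonyl, C13 = CH2OAc carbon).

## Route

Step 1
Reactants: 1 nerol
Product: 2 neryl PMB ether, 1-({[(2Z)-3,7-dimethylocta-2,6-dien-1-yl]oxy}methyl)-4-methoxybenzene
Conditions: NaH, PMBCl, Bu4NI (cat.), THF, 0 °C to rt
Reagents that add atoms: 4-methoxybenzyl chloride (COc1ccc(CCl)cc1)
Why: Williamson etherification of the primary allylic alkoxide protects the C6 oxygen as an ether that survives the acid, organolithium and Lewis acid steps that follow; no stereocentre is formed and the (Z)-alkene is untouched.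

Step 2
Reactants: 2 neryl PMB ether
Product: 5 (4Z)-6-(PMB-oxy)-4-methylhex-4-enal, via distal epoxide 3 (not isolated), via vicinal diol 4 (not isolated)
Conditions: mCPBA, CH2Cl2, 0 °C; then H5IO6, THF/H2O, 0 °C
Reagents that add atoms: mCPBA (OOC(=O)c1cccc(Cl)c1), water (O)
Why: Prilezhaev epoxidation goes to the distal, more electron-rich trisubstituted alkene (the proximal one is deactivated by the allylic ether), and periodic acid hydrolyses the epoxide and cleaves the diol (Malaprade cleavage) to the C1 aldehyde, so no stereocentre survives.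

Step 3
Reactants: 5 (4Z)-6-(PMB-oxy)-4-methylhex-4-enal
Product: 7 (6Z)-3-hydroxy-8-(PMB-oxy)-6-methyloct-6-en-2-one (racemic at the carbinol), via enol ether carbinol 6 (not isolated)
Conditions: ethyl vinyl ether, t-BuLi, THF, −78 to 0 °C; 5, −78 °C; then 1 M HCl, THF, rt
Reagents that add atoms: ethyl vinyl ether (C=COCC), water (O)
Why: 1-Ethoxyvinyllithium, an acetyl anion equivalent, adds 1,2 to the aldehyde and mild acid hydrolysis of the enol ether unveils the methyl ketone (acyloin synthesis); the carbinol centre is racemic and is erased in step 4.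

Step 4
Reactants: 7 (6Z)-3-hydroxy-8-(PMB-oxy)-6-methyloct-6-en-2-one
Product: 8 (6Z)-8-(PMB-oxy)-6-methyloct-6-ene-2,3-dione
Conditions: Dess–Martin periodinane, CH2Cl2, rt
Reagents that add atoms: none
Why: Dess–Martin oxidation of the secondary α-hydroxy ketone gives the vicinal diketone without touching the ether or the alkene; no stereocentre remains.

Step 5
Reactants: 9 S-ethyl ethanethioate
Product: 10 [1-(ethylsulfanyl)ethenyl]oxy(trimethyl)silane
Conditions: LDA, TMSCl, THF, −78 °C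
Reagents that add atoms: chlorotrimethylsilane (C[Si](C)(C)Cl)
Why: Kinetic deprotonation of the thioester and O-silylation of the enolate give the silyl ketene thioacetal (enolsilane formation).

Step 6
Reactants: 8 (6Z)-8-(PMB-oxy)-6-methyloct-6-ene-2,3-dione; 10 [1-(ethylsulfanyl)ethenyl]oxy(trimethyl)silane
Product: 11 S-ethyl (3R,7Z)-9-(PMB-oxy)-3,7-dimethyl-4-oxo-3-(TMS-oxy)non-7-enethioate
Conditions: Cu(OTf)2 (10 mol %), (R,R)-t-Bu-box (11 mol %), THF, −78 °C
Reagents that add atoms: none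
Why: Evans copper–bisoxazoline Mukaiyama aldol: the diketone chelates copper through both carbonyls, the enolsilane attacks the less hindered methyl-ketone carbonyl (C10) on the face left open by the tert-butyl groups and the silyl group moves to the aldolate oxygen, which sets C10 (R) and leaves C1 as the ketone.

Step 7
Reactants: 11 S-ethyl (3R,7Z)-9-(PMB-oxy)-3,7-dimethyl-4-oxo-3-(TMS-oxy)non-7-enethioate
Product: 12 (3R,7Z)-9-(PMB-oxy)-3,7-dimethyl-4-oxo-3-(TMS-oxy)non-7-enal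
Conditions: Et3SiH, 10% Pd/C, acetone, rt
Reagents that add atoms: none
Why: Fukuyama reduction (oxidative addition of palladium into the C–S bond, hydride transfer from Et3SiH) gives the C8 aldehyde chemoselectively; ketone, alkene, ethers and the C10 centre are untouched.

Step 8
Reactants: 12 (3R,7Z)-9-(PMB-oxy)-3,7-dimethyl-4-oxo-3-(TMS-oxy)non-7-enal; 13 methyl propiolate
Product: 15 methyl (4S,6R,10Z)-4,6-dihydroxy-12-(PMB-oxy)-6,10-dimethyl-7-oxododec-10-en-2-ynoate, via silyl ether alkynol 14 (not isolated)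
Conditions: Me2Zn, (R,R)-ProPhenol (20 mol %), Ph3PO (40 mol %), toluene, 0 °C; then 1 M HCl, THF, 0 °C
Reagents that add atoms: none
Why: Trost ProPhenol–zinc alkynylation adds the zinc acetylide of methyl propiolate to one face of the aldehyde under ligand control, setting C8 (S), and the dilute acid work-up cleaves only the labile tertiary trimethylsilyl ether.

Step 9
Reactants: 15 methyl (4S,6R,10Z)-4,6-dihydroxy-12-(PMB-oxy)-6,10-dimethyl-7-oxododec-10-en-2-ynoate
Product: 16 methyl (4S,6R,10Z)-4-(TBS-oxy)-6-hydroxy-12-(PMB-oxy)-6,10-dimethyl-7-oxododec-10-en-2-ynoate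
Conditions: TBSCl, imidazole, DMF, 0 °C
Reagents that add atoms: tert-butyldimethylsilyl chloride (CC(C)(C)[Si](C)(C)Cl)
Why: Imidazole-promoted silylation takes only the secondary propargylic hydroxyl, because the tertiary α-ketol hydroxyl is too hindered; no stereocentre changes.

Step 10
Reactants: 16 methyl (4S,6R,10Z)-4-(TBS-oxy)-6-hydroxy-12-(PMB-oxy)-6,10-dimethyl-7-oxododec-10-en-2-ynoate
Product: 17 methyl (2Z,4S,6R,10Z)-4-(TBS-oxy)-6-hydroxy-2-(hydroxymethyl)-3-iodo-12-(PMB-oxy)-6,10-dimethyl-7-oxododeca-2,10-dienoate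
Conditions: MgI2, HCHO (monomer), CH2Cl2, 0 °C
Reagents that add atoms: magnesium diiodide ([Mg+2].[I-].[I-]), formaldehyde (C=O)
Why: Proposed new method: iodide adds in conjugate fashion to the magnesium-activated ynoate to give a β-iodo allenolate whose α-carbon (C11) is captured by formaldehyde, the (Z)-isomer with iodine cis to the ester being the kinetic product as in the known cases; the closest known reaction is the MgI2- or Et2AlI-mediated halo-aldol (β-iodo Morita–Baylis–Hillman) reaction of propiolates and ynones with aldehydes.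

Step 11
Reactants: 17 methyl (2Z,4S,6R,10Z)-4-(TBS-oxy)-6-hydroxy-2-(hydroxymethyl)-3-iodo-12-(PMB-oxy)-6,10-dimethyl-7-oxododeca-2,10-dienoate
Product: 18 methyl (2Z,4S,6R,10Z)-6-acetoxy-2-(acetoxymethyl)-4-(TBS-oxy)-3-iodo-12-(PMB-oxy)-6,10-dimethyl-7-oxododeca-2,10-dienoate
Conditions: Ac2O, DMAP, Et3N, CH2Cl2, rt to 35 °C
Reagents that add atoms: acetic anhydride (CC(=O)OC(C)=O)
Why: DMAP-catalysed acyl transfer (Steglich acetylation) esterifies both the primary allylic hydroxyl (C13) and the tertiary α-ketol hydroxyl (C10), the silyl and benzyl ethers staying in place.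

Step 12
Reactants: 18 methyl (2Z,4S,6R,10Z)-6-acetoxy-2-(acetoxymethyl)-4-(TBS-oxy)-3-iodo-12-(PMB-oxy)-6,10-dimethyl-7-oxododeca-2,10-dienoate
Product: 19 methyl (2Z,4S,6R,10Z)-6-acetoxy-2-(acetoxymethyl)-4-(TBS-oxy)-12-hydroxy-3-iodo-6,10-dimethyl-7-oxododeca-2,10-dienoate
Conditions: DDQ, CH2Cl2/pH 7 buffer, 0 °C
Reagents that add atoms: none
Why: DDQ oxidises the electron-rich PMB ether to an oxocarbenium ion that water hydrolyses, freeing the (Z)-allylic alcohol while acetates, silyl ether and alkenyl iodide are inert.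

Step 13
Reactants: 19 methyl (2Z,4S,6R,10Z)-6-acetoxy-2-(acetoxymethyl)-4-(TBS-oxy)-12-hydroxy-3-iodo-6,10-dimethyl-7-oxododeca-2,10-dienoate
Product: 20 methyl (2Z,4S,6R)-6-acetoxy-2-(acetoxymethyl)-4-(TBS-oxy)-9-[(2R,3S)-3-(hydroxymethyl)-2-methyloxiran-2-yl]-3-iodo-6-methyl-7-oxonon-2-enoate
Conditions: Ti(OiPr)4 (20 mol %), L-(+)-diethyl tartrate (24 mol %), t-BuOOH, 4 Å MS, CH2Cl2, −20 °C
Reagents that add atoms: tert-butyl hydroperoxide (CC(C)(C)OO)
Why: Sharpless asymmetric epoxidation: the titanium tartrate binds the allylic alcohol and delivers the peroxide oxygen to one face of the (Z)-alkene, L-(+)-tartrate giving the (4R,5S) cis-epoxide (same sense as nerol to (2S,3R)-epoxynerol), and the electron-poor iodoenoate does not react.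

Step 14
Reactants: 20 methyl (2Z,4S,6R)-6-acetoxy-2-(acetoxymethyl)-4-(TBS-oxy)-9-[(2R,3S)-3-(hydroxymethyl)-2-methyloxiran-2-yl]-3-iodo-6-methyl-7-oxonon-2-enoate
Product: 21 methyl (2Z,4S,6R)-6-acetoxy-2-(acetoxymethyl)-4-(TBS-oxy)-9-[(2R,3R)-3-formyl-2-methyloxiran-2-yl]-3-iodo-6-methyl-7-oxonon-2-enoate
Conditions: TEMPO (10 mol %), PhI(OAc)2, CH2Cl2, rt
Reagents that add atoms: none
Why: Oxoammonium (TEMPO/PhI(OAc)2) oxidation of the primary epoxy alcohol stops at the aldehyde under nearly neutral conditions, so the epoxide and all stereocentres are kept (the descriptor at C5 changes only because the priorities change).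

Step 15
Reactants: 21 methyl (2Z,4S,6R)-6-acetoxy-2-(acetoxymethyl)-4-(TBS-oxy)-9-[(2R,3R)-3-formyl-2-methyloxiran-2-yl]-3-iodo-6-methyl-7-oxonon-2-enoate
Product: 23 (4R,5S,6S,8S,10R)-10,13-diacetoxy-8-(TBS-oxy)-4,5-epoxy-1-oxogermacr-7(11)-en-12,6-olide, via hydroxy enoate 22 (not isolated)
Conditions: CrCl2 (8 equiv), NiCl2 (0.1 equiv), DMSO, rt, 2 mM (slow addition)
Reagents that add atoms: none
Why: Nozaki–Hiyama–Kishi reaction: zerovalent nickel inserts into the C–I bond, transmetallation gives an ester-chelated alkenylchromium species that adds to the epoxy aldehyde anti to the oxirane C–O bond (Felkin–Anh), setting C6 (S) while closing the ten-membered ring through the C6–C7 bond, and the alkoxide, held cis to the ester, lactonises to the butenolide.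

Step 16
Reactants: 23 (4R,5S,6S,8S,10R)-10,13-diacetoxy-8-(TBS-oxy)-4,5-epoxy-1-oxogermacr-7(11)-en-12,6-olide
Product: 24 (4R,5S,6S,7R,8S,10R,11R)-10,13-diacetoxy-8-(TBS-oxy)-4,5-epoxy-1-oxogermacran-12,6-olide
Conditions: H2 (50 bar), 5% Rh/Al2O3, EtOAc, rt
Reagents that add atoms: none
Why: Heterogeneous syn-hydrogenation delivers both hydrogens to the butenolide face that carries H-6, the other face being blocked by C5 and by the silyloxy group at C8, which gives the all-cis lactone and sets C7 and C11 (rhodium is chosen to avoid hydrogenolysis of the allylic acetate and of the epoxide).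

Step 17
Reactants: 24 (4R,5S,6S,7R,8S,10R,11R)-10,13-diacetoxy-8-(TBS-oxy)-4,5-epoxy-1-oxogermacran-12,6-olide
Product: 25 (4R,5S,6S,7S,8S,10R,11R)-10,13-diacetoxy-4,5-epoxy-8-hydroxy-1-oxogermacran-12,6-olide
Conditions: HF·pyridine, pyridine, THF, 0 °C to rt
Reagents that add atoms: none
Why: Fluoride-induced desilylation under pyridine buffering frees the C8 hydroxyl without epoxide opening, acetate loss or epimerisation at C11 (the C7 descriptor changes only because the priorities change).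

Step 18
Reactants: 25 (4R,5S,6S,7S,8S,10R,11R)-10,13-diacetoxy-4,5-epoxy-8-hydroxy-1-oxogermacran-12,6-olide
Product: 26 (4R,5S,6S,7S,8S,10R,11R)-10,13-diacetoxy-4,5-epoxy-8-(methacryloyloxy)-1-oxogermacran-12,6-olide (target)
Conditions: methacrylic anhydride, DMAP, Et3N, CH2Cl2, 0 °C
Reagents that add atoms: methacrylic anhydride (C=C(C)C(=O)OC(=O)C(C)=C)
Why: DMAP-catalysed acylation (Steglich-type acyl transfer) of the only free hydroxyl installs the methacrylate; no stereocentre is touched.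

## Compound list

1 | nerol, (2Z)-3,7-dimethylocta-2,6-dien-1-ol | CC(C)=CCC/C(C)=C\CO | starting material
2 | 1-({[(2Z)-3,7-dimethylocta-2,6-dien-1-yl]oxy}methyl)-4-methoxybenzene | CC(C)=CCC/C(C)=C\COCc1ccc(OC)cc1 | intermediate
3 | 3-[(3Z)-5-((4-methoxybenzyl)oxy)-3-methylpent-3-en-1-yl]-2,2-dimethyloxirane (racemic) | CC1(C)OC1CC/C(C)=C\COCc1ccc(OC)cc1 | intermediate
4 | (6Z)-8-((4-methoxybenzyl)oxy)-2,6-dimethyloct-6-ene-2,3-diol (racemic) | CC(C)(O)C(O)CC/C(C)=C\COCc1ccc(OC)cc1 | intermediate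
5 | (4Z)-6-((4-methoxybenzyl)oxy)-4-methylhex-4-enal | O=CCC/C(C)=C\COCc1ccc(OC)cc1 | intermediate
6 | (6Z)-2-ethoxy-8-((4-methoxybenzyl)oxy)-6-methylocta-1,6-dien-3-ol (racemic) | C=C(OCC)C(O)CC/C(C)=C\COCc1ccc(OC)cc1 | intermediate
7 | (6Z)-3-hydroxy-8-((4-methoxybenzyl)oxy)-6-methyloct-6-en-2-one (racemic) | CC(=O)C(O)CC/C(C)=C\COCc1ccc(OC)cc1 | intermediate
8 | (6Z)-8-((4-methoxybenzyl)oxy)-6-methyloct-6-ene-2,3-dione | CC(=O)C(=O)CC/C(C)=C\COCc1ccc(OC)cc1 | intermediate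
9 | S-ethyl ethanethioate | CCSC(C)=O | starting material
10 | [1-(ethylsulfanyl)ethenyl]oxy(trimethyl)silane | C=C(O[Si](C)(C)C)SCC | intermediate
11 | S-ethyl (3R,7Z)-9-((4-methoxybenzyl)oxy)-3,7-dimethyl-4-oxo-3-((trimethylsilyl)oxy)non-7-enethioate | CCSC(=O)C[C@@](C)(O[Si](C)(C)C)C(=O)CC/C(C)=C\COCc1ccc(OC)cc1 | intermediate
12 | (3R,7Z)-9-((4-methoxybenzyl)oxy)-3,7-dimethyl-4-oxo-3-((trimethylsilyl)oxy)non-7-enal | O=CC[C@@](C)(O[Si](C)(C)C)C(=O)CC/C(C)=C\COCc1ccc(OC)cc1 | intermediate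
13 | methyl propiolate (methyl prop-2-ynoate) | C#CC(=O)OC | starting material
14 | methyl (4S,6R,10Z)-4-hydroxy-12-((4-methoxybenzyl)oxy)-6,10-dimethyl-7-oxo-6-((trimethylsilyl)oxy)dodec-10-en-2-ynoate | COC(=O)C#C[C@@H](O)C[C@@](C)(O[Si](C)(C)C)C(=O)CC/C(C)=C\COCc1ccc(OC)cc1 | intermediate
15 | methyl (4S,6R,10Z)-4,6-dihydroxy-12-((4-methoxybenzyl)oxy)-6,10-dimethyl-7-oxododec-10-en-2-ynoate | COC(=O)C#C[C@@H](O)C[C@@](C)(O)C(=O)CC/C(C)=C\COCc1ccc(OC)cc1 | intermediate
16 | methyl (4S,6R,10Z)-4-((tert-butyldimethylsilyl)oxy)-6-hydroxy-12-((4-methoxybenzyl)oxy)-6,10-dimethyl-7-oxododec-10-en-2-ynoate | COC(=O)C#C[C@@H](O[Si](C)(C)C(C)(C)C)C[C@@](C)(O)C(=O)CC/C(C)=C\COCc1ccc(OC)cc1 | intermediate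
17 | methyl (2Z,4S,6R,10Z)-4-((tert-butyldimethylsilyl)oxy)-6-hydroxy-2-(hydroxymethyl)-3-iodo-12-((4-methoxybenzyl)oxy)-6,10-dimethyl-7-oxododeca-2,10-dienoate | COC(=O)/C(CO)=C(\I)[C@@H](O[Si](C)(C)C(C)(C)C)C[C@@](C)(O)C(=O)CC/C(C)=C\COCc1ccc(OC)cc1 | intermediate
18 | methyl (2Z,4S,6R,10Z)-6-acetoxy-2-(acetoxymethyl)-4-((tert-butyldimethylsilyl)oxy)-3-iodo-12-((4-methoxybenzyl)oxy)-6,10-dimethyl-7-oxododeca-2,10-dienoate | COC(=O)/C(COC(C)=O)=C(\I)[C@@H](O[Si](C)(C)C(C)(C)C)C[C@@](C)(OC(C)=O)C(=O)CC/C(C)=C\COCc1ccc(OC)cc1 | intermediate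
19 | methyl (2Z,4S,6R,10Z)-6-acetoxy-2-(acetoxymethyl)-4-((tert-butyldimethylsilyl)oxy)-12-hydroxy-3-iodo-6,10-dimethyl-7-oxododeca-2,10-dienoate | COC(=O)/C(COC(C)=O)=C(\I)[C@@H](O[Si](C)(C)C(C)(C)C)C[C@@](C)(OC(C)=O)C(=O)CC/C(C)=C\CO | intermediate
20 | methyl (2Z,4S,6R)-6-acetoxy-2-(acetoxymethyl)-4-((tert-butyldimethylsilyl)oxy)-9-[(2R,3S)-3-(hydroxymethyl)-2-methyloxiran-2-yl]-3-iodo-6-methyl-7-oxonon-2-enoate | COC(=O)/C(COC(C)=O)=C(\I)[C@@H](O[Si](C)(C)C(C)(C)C)C[C@@](C)(OC(C)=O)C(=O)CC[C@@]1(C)O[C@H]1CO | intermediate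
21 | methyl (2Z,4S,6R)-6-acetoxy-2-(acetoxymethyl)-4-((tert-butyldimethylsilyl)oxy)-9-[(2R,3R)-3-formyl-2-methyloxiran-2-yl]-3-iodo-6-methyl-7-oxonon-2-enoate | COC(=O)/C(COC(C)=O)=C(\I)[C@@H](O[Si](C)(C)C(C)(C)C)C[C@@](C)(OC(C)=O)C(=O)CC[C@@]1(C)O[C@H]1C=O | intermediate
22 | methyl (4R,5S,6S,8S,10R,7(11)E)-10,13-diacetoxy-8-((tert-butyldimethylsilyl)oxy)-4,5-epoxy-6-hydroxy-1-oxogermacr-7(11)-en-12-oate (ring closed at C6–C7, lactone still open) | CC(C)(C)[Si](C)(C)O[C@H]1C[C@@](C)(OC(C)=O)C(=O)CC[C@@]2(C)O[C@H]2[C@@H](O)/C1=C(/COC(C)=O)C(=O)OC | intermediate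
23 | (4R,5S,6S,8S,10R)-10,13-diacetoxy-8-((tert-butyldimethylsilyl)oxy)-4,5-epoxy-1-oxogermacr-7(11)-en-12,6-olide | CC(C)(C)[Si](C)(C)O[C@H]1C[C@@](C)(OC(C)=O)C(=O)CC[C@@]2(C)O[C@H]2[C@H]2OC(=O)C(COC(C)=O)=C21 | intermediate
24 | (4R,5S,6S,7R,8S,10R,11R)-10,13-diacetoxy-8-((tert-butyldimethylsilyl)oxy)-4,5-epoxy-1-oxogermacran-12,6-olide | CC(C)(C)[Si](C)(C)O[C@H]1C[C@@](C)(OC(C)=O)C(=O)CC[C@@]2(C)O[C@H]2[C@H]2OC(=O)[C@@H](COC(C)=O)[C@H]21 | intermediate
25 | (4R,5S,6S,7S,8S,10R,11R)-10,13-diacetoxy-4,5-epoxy-8-hydroxy-1-oxogermacran-12,6-olide | O[C@H]1C[C@@](C)(OC(C)=O)C(=O)CC[C@@]2(C)O[C@H]2[C@H]2OC(=O)[C@@H](COC(C)=O)[C@H]21 | intermediate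
26 | (4R,5S,6S,7S,8S,10R,11R)-10,13-diacetoxy-4,5-epoxy-8-(methacryloyloxy)-1-oxogermacran-12,6-olide (CNP0166747.1) | C=C(C)C(=O)O[C@H]1C[C@@](C)(OC(C)=O)C(=O)CC[C@@]2(C)O[C@H]2[C@H]2OC(=O)[C@@H](COC(C)=O)[C@H]21 | target

## Step count and weak points

Total step count: 18. Longest linear sequence: 17 steps (steps 1–4 and 6–18, from nerol); step 5 is a one-step side branch.

The three steps most likely to fail:

Step 10 (halo-aldol on a β-substituted ynoate with formaldehyde; reactivity and alkene geometry are unproven). The fallback gives up the alkenyl iodide and closes the ring with an allyl nucleophile; it sets out from 16 and comes back at 24. Copper hydride ([(Ph3P)CuH]6, toluene) adds hydride to C7 of the ynoate and the copper allenolate is trapped with formaldehyde to give the 2-(hydroxymethyl) enoate F1. Ac2O/DMAP gives the bis-acetate F2, DDQ gives the allylic alcohol F3, Ti(OiPr)4/L-(+)-diethyl tartrate/t-BuOOH gives the epoxy alcohol F4, and TEMPO/PhI(OAc)2 gives the epoxy aldehyde F5. Pd(PPh3)4 (cat.) with InI then turns the allylic acetate into an allylindium that adds through C7 to the aldehyde (Barbier-type closure of the same C6–C7 bond; the cis-lactone is expected from the cyclic transition state, Felkin sense at C6), and lactonisation gives the α-methylene lactone F6. CuCl/NaOtBu/Xantphos-catalysed conjugate borylation with B2pin2 and MeOH (enolate protonated on the convex face) gives the boronate F7, NaBO3 gives the 13-alcohol F8, and acetylation returns to 24.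

Step 15 (ten-membered ring closure with a hindered tetrasubstituted alkenyl iodide next to an epoxy aldehyde). The fallback closes the same C6–C7 bond at the acyl oxidation level and sets C6 afterwards; it sets out from 20 and comes back at 23. TEMPO/PhI(OAc)2 in MeCN/H2O oxidises 20 to the glycidic acid F9, and 2,2'-dipyridyl disulfide/PPh3 gives the S-pyridin-2-yl thioester F10. A Kishi-type macroketonisation (NiBr2 with 4,4'-di-tert-butyl-2,2'-bipyridine, Cp2ZrCl2, Zn, 1,3-dimethyl-2-imidazolidinone) gives the macrocyclic epoxy enone F11. Zn(BH4)2 at −78 °C reduces the doubly activated C6 ketone anti to the epoxide, and the alkoxide lactonises to 23.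

Step 16 (hydrogenation of a tetrasubstituted butenolide; slow reaction, loss of the allylic acetate or the wrong face are possible). The fallback replaces hydrogenation by hydride addition followed by re-oxygenation of C13; it sets out from 23 and comes back at 24. A copper hydride ([(Ph3P)CuH]6) adds hydride to C7 on the H-6 face and the enolate expels the C13 acetate (SN2′) to give the α-methylene lactone F6. This is then carried through the boronate F7 and the 13-alcohol F8 to 24 exactly as in the fallback for step 10; kinetic protonation of the boryl enolate sets C11.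

Further compounds

F1 | step 10 | methyl (2Z,4S,6R,10Z)-4-((tert-butyldimethylsilyl)oxy)-6-hydroxy-2-(hydroxymethyl)-12-((4-methoxybenzyl)oxy)-6,10-dimethyl-7-oxododeca-2,10-dienoate | COC(=O)/C(CO)=C\[C@@H](O[Si](C)(C)C(C)(C)C)C[C@@](C)(O)C(=O)CC/C(C)=C\COCc1ccc(OC)cc1
F2 | step 10 | methyl (2Z,4S,6R,10Z)-6-acetoxy-2-(acetoxymethyl)-4-((tert-butyldimethylsilyl)oxy)-12-((4-methoxybenzyl)oxy)-6,10-dimethyl-7-oxododeca-2,10-dienoate | COC(=O)/C(COC(C)=O)=C\[C@@H](O[Si](C)(C)C(C)(C)C)C[C@@](C)(OC(C)=O)C(=O)CC/C(C)=C\COCc1ccc(OC)cc1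
F3 | step 10 | methyl (2Z,4S,6R,10Z)-6-acetoxy-2-(acetoxymethyl)-4-((tert-butyldimethylsilyl)oxy)-12-hydroxy-6,10-dimethyl-7-oxododeca-2,10-dienoate | COC(=O)/C(COC(C)=O)=C\[C@@H](O[Si](C)(C)C(C)(C)C)C[C@@](C)(OC(C)=O)C(=O)CC/C(C)=C\CO
F4 | step 10 | methyl (2Z,4S,6R)-6-acetoxy-2-(acetoxymethyl)-4-((tert-butyldimethylsilyl)oxy)-9-[(2R,3S)-3-(hydroxymethyl)-2-methyloxiran-2-yl]-6-methyl-7-oxonon-2-enoate | COC(=O)/C(COC(C)=O)=C\[C@@H](O[Si](C)(C)C(C)(C)C)C[C@@](C)(OC(C)=O)C(=O)CC[C@@]1(C)O[C@H]1CO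
F5 | step 10 | methyl (2Z,4S,6R)-6-acetoxy-2-(acetoxymethyl)-4-((tert-butyldimethylsilyl)oxy)-9-[(2R,3R)-3-formyl-2-methyloxiran-2-yl]-6-methyl-7-oxonon-2-enoate | COC(=O)/C(COC(C)=O)=C\[C@@H](O[Si](C)(C)C(C)(C)C)C[C@@](C)(OC(C)=O)C(=O)CC[C@@]1(C)O[C@H]1C=O
F6 | step 10 | (4R,5S,6S,7R,8S,10R)-10-acetoxy-8-((tert-butyldimethylsilyl)oxy)-4,5-epoxy-1-oxogermacr-11(13)-en-12,6-olide | CC(C)(C)[Si](C)(C)O[C@H]1C[C@@](C)(OC(C)=O)C(=O)CC[C@@]2(C)O[C@H]2[C@H]2OC(=O)C(=C)[C@H]21
F7 | step 10 | (4R,5S,6S,7R,8S,10R,11S)-10-acetoxy-8-((tert-butyldimethylsilyl)oxy)-4,5-epoxy-1-oxo-13-(4,4,5,5-tetramethyl-1,3,2-dioxaborolan-2-yl)germacran-12,6-olide | CC(C)(C)[Si](C)(C)O[C@H]1C[C@@](C)(OC(C)=O)C(=O)CC[C@@]2(C)O[C@H]2[C@H]2OC(=O)[C@@H](CB3OC(C)(C)C(C)(C)O3)[C@H]21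
F8 | step 10 | (4R,5S,6S,7R,8S,10R,11R)-10-acetoxy-8-((tert-butyldimethylsilyl)oxy)-4,5-epoxy-13-hydroxy-1-oxogermacran-12,6-olide | CC(C)(C)[Si](C)(C)O[C@H]1C[C@@](C)(OC(C)=O)C(=O)CC[C@@]2(C)O[C@H]2[C@H]2OC(=O)[C@@H](CO)[C@H]21
F9 | step 15 | methyl (2Z,4S,6R)-6-acetoxy-2-(acetoxymethyl)-4-((tert-butyldimethylsilyl)oxy)-9-[(2R,3R)-3-carboxy-2-methyloxiran-2-yl]-3-iodo-6-methyl-7-oxonon-2-enoate | COC(=O)/C(COC(C)=O)=C(\I)[C@@H](O[Si](C)(C)C(C)(C)C)C[C@@](C)(OC(C)=O)C(=O)CC[C@@]1(C)O[C@H]1C(=O)O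
F10 | step 15 | methyl (2Z,4S,6R)-6-acetoxy-2-(acetoxymethyl)-4-((tert-butyldimethylsilyl)oxy)-3-iodo-6-methyl-9-[(2R,3R)-2-methyl-3-((pyridin-2-ylsulfanyl)carbonyl)oxiran-2-yl]-7-oxonon-2-enoate | COC(=O)/C(COC(C)=O)=C(\I)[C@@H](O[Si](C)(C)C(C)(C)C)C[C@@](C)(OC(C)=O)C(=O)CC[C@@]1(C)O[C@H]1C(=O)Sc1ccccn1
F11 | step 15 | methyl (4R,5R,8S,10R,7(11)Z)-10,13-diacetoxy-8-((tert-butyldimethylsilyl)oxy)-4,5-epoxy-1,6-dioxogermacr-7(11)-en-12-oate | CC(C)(C)[Si](C)(C)O[C@H]1C[C@@](C)(OC(C)=O)C(=O)CC[C@@]2(C)O[C@H]2C(=O)/C1=C(/COC(C)=O)C(=O)OC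
F0 | step 16 | none | none
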